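The numbers in the tables are simulated for substances that don't exist, noise included.

At early times these flasks move quickly and then stop: by 8.00 min the teal run has lost 32.4 % of its electrophile, by 20.0 min the electrophile reads 61.5 %, and at 80.0 min it still reads 61.3 %, so we will not spend the next runs on more time.

in all of them: electrophile 0.50 M
- teal: nucleophile 0.60 M; protic impurity 0.50 M; run made earlier
- green: nucleophile 0.56 M; protic impurity 0.50 M; run made earlier
- blue: nucleophile 0.49 M; protic impurity 0.50 M; run made earlier
- Sunday's: nucleophile 0.500 M; protic impurity 0.500 M; time 80 min
- Monday's: nucleophile 0.650 M; protic impurity 0.500 M; time 80 min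

- teal (time / min: electrophile / %, target / %): 8.00: 67.6, 30.8; 20.0: 61.5, 35.2; 40.0: 60.8, 37.1; 60.0: 61.1, 36.4; 80.0: 61.3, 35.8
- green (time / min: electrophile / %, target / %): 15.0: 65.2, 33.1; 30.0: 63.8, 34.7; 50.0: 63.2, 33.8; 60.0: 63.9, 33.2; 80.0: 63.4, 34.0
- blue (time / min: electrophile / %, target / %): 8.00: 72.3, 25.6; 20.0: 67.8, 30.3; 40.0: 67.4, 30.9; 60.0: 67.7, 30.0; 80.0: 68.4, 30.4

(standard deviation of a reading: 0.5 percentage points)

- the analysis behind the earlier runs scatters by 0.5 percentage points, standard deviation

* part of the electrophile that has reacted at the end, Sunday's
* part of the electrophile that has reacted at the end, Monday's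
* what raising the concentration of nucleophile from its lowest to its highest value here does to the part of the electrophile that has reacted (changes below 5 percentage points count as none) (no change / it rises / it falls)

What we must decide is how much nucleophile to charge, and that hangs on one number taken from the last reading of each run: the electrophile reacted per mole of nucleophile charged. It comes to 0.323 in the teal run, 0.327 in the green run and 0.322 in the blue run, and with readings that scatter by 0.5 percentage points we cannot tell these apart, so we carry their mean, 0.324, as the nucleophile's yield. These runs stall with electrophile left and a steady yield, so we take nucleophile as the limiting reagent and reckon the part reacted as the yield times the nucleophile charged, divided by the electrophile charged. That gives 32.4 % for Sunday's flask and 42.1 % for Monday's, a gain of 9.7 points, larger than the 5 points that counts as a change, so we would charge the higher amount and keep 80 min.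

The forecast, made from the same runs, gives 32.8 % and 42 %, with the trend it rises, on the ground that “the plateau depends smoothly on nucleophile”; its numbers lie close to ours but are not the same.

The simulation gives 32.6 % for Sunday's flask and 41.8 % for Monday's, and the trend is it rises, by 9.2 points.

    nucleophile + acid set free ⇌ protonated nucleophile, settled at all times (K = 2800 L mol⁻¹)
    nucleophile + protic impurity → quenched reagent (k = 0.00290 L mol⁻¹ s⁻¹)
    electrophile + nucleophile ⇌ acid set free + target (K = 1.30, k = 0.00300 L mol⁻¹ s⁻¹)
    nucleophile + target → over-reaction product (k = 8.00 × 10⁻⁴ L mol⁻¹ s⁻¹)

Monday's flask ends with 0.74 % of its nucleophile unbound, less than the 58 % of its electrophile. One more flask, like Monday's but charged with 2.6 M of nucleophile, has by the yield a reckoned demand of 0.842 M of electrophile, more than the 0.50 M charged, so by this reckoning electrophile becomes the limiting reagent in that flask. That flask ends with 0 % of its electrophile and 24 % of its nucleophile unbound, and with 94.1 % of the electrophile charged standing as over-reaction product.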